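The route rests on the C1–C2 bond of ring B. C1, the sp3 carbon carrying the pendant ring, is para-hydroxybenzylic through the C4' hydroxyl and can therefore be unmasked as the exocyclic carbon of a p-quinone methide. C2 is the CH2 of a ring A (E)-arylidene succinate (C3=C4) and is acidic as a vinylogous ester position. In one operation base expels sulfinate from a racemic diarylmethyl sulfone and the C2 dienolate closes ring B onto C1, setting C1 and C2 (trans) under control of a chiral ammonium ion. The precursor is a benzyl/MOM-protected diarylmethyl p-tolyl sulfone with a free C4' phenol and an ortho arylidene succinate.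

Key step: step 8

Locants: ring A is the benzo ring (C4a–C8a), ring B is C1–C4, the pendant ring is C1'–C6'; the same locants are used for all intermediates.
Assumption: the cinchona salt of step 8 is taken to be whichever pseudo-enantiomer exposes the face of the quinone methide that leads to (1R).

Step 1
Reactants: 1 3,4-bis(benzyloxy)benzaldehyde
Product: 2 2-bromo-4,5-bis(benzyloxy)benzaldehyde
Conditions: Br2, NaOAc, AcOH, rt
Reagents that add atoms: bromine, BrBr
Why: Electrophilic aromatic bromination should go para to the 3-benzyloxy group and ortho to the formyl group, the only alkoxy-activated position that is not flanked by two substituents, as is usual for 3,4-dialkoxybenzaldehydes.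

Step 2
Reactants: 3 catechol
Product: 4 2-(methoxymethoxy)phenol
Conditions: 3 (2.5 equiv), NaH (1.0 equiv), THF–DMF, 0 °C; MOMCl (1.0 equiv), 0 °C to rt
Reagents that add atoms: chloromethyl methyl ether, COCCl
Why: Williamson O-alkylation of the monosodium catecholate with catechol in excess should stop at the mono-ether, and unreacted catechol is removed with water.

Step 3
Reactants: 4 2-(methoxymethoxy)phenol
Product: 5 4-bromo-2-(methoxymethoxy)phenol
Conditions: NBS, MeCN, −20 °C to 0 °C
Reagents that add atoms: N-bromosuccinimide, O=C1CCC(=O)N1Br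
Why: Electrophilic aromatic bromination is directed para to the free hydroxyl, the stronger activator, and the acid-free conditions spare the MOM acetal.

Step 4
Reactants: 5 4-bromo-2-(methoxymethoxy)phenol
Product: 6 2-[4-bromo-2-(methoxymethoxy)phenoxy]tetrahydro-2H-pyran (racemic)
Conditions: 3,4-dihydro-2H-pyran, PPTS (cat.), CH2Cl2, rt
Reagents that add atoms: 3,4-dihydro-2H-pyran, C1=COCCC1
Why: Acid-catalysed tetrahydropyranylation of the phenol under PPTS, which is too weak to touch the MOM ether; the acetal carbon forms without control and is removed again in step 7.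

Step 5
Reactants: 6 2-[4-bromo-2-(methoxymethoxy)phenoxy]tetrahydro-2H-pyran; 2 2-bromo-4,5-bis(benzyloxy)benzaldehyde
Product: 9 2-[4-[[4,5-bis(benzyloxy)-2-bromophenyl](methoxy)methyl]-2-(methoxymethoxy)phenoxy]tetrahydro-2H-pyran (diastereomer mixture), via aryllithium 7 (not isolated), via lithium alkoxide 8 (not isolated)
Conditions: 6, n-BuLi, THF, −78 °C; then 2, −78 °C; then MeI, DMPU, −78 °C to rt
Reagents that add atoms: iodomethane, CI
Why: Bromine–lithium exchange, 1,2-addition of the aryllithium to the aldehyde and Williamson O-methylation of the lithium alkoxide in one pot; the benzhydryl carbon forms without control, which is harmless because it becomes the planar quinone methide carbon in step 8.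

Step 6
Reactants: 9 2-[4-[[4,5-bis(benzyloxy)-2-bromophenyl](methoxy)methyl]-2-(methoxymethoxy)phenoxy]tetrahydro-2H-pyran; 10 dimethyl itaconate
Product: 11 dimethyl (E)-2-[[4,5-bis(benzyloxy)-2-[methoxy[3-(methoxymethoxy)-4-(tetrahydro-2H-pyran-2-yloxy)phenyl]methyl]phenyl]methylidene]butanedioate
Conditions: Pd2(dba)3 (2.5 mol %), [(t-Bu)3PH]BF4 (10 mol %), Cy2NMe, 10 (2 equiv), 1,4-dioxane, 80 °C
Reagents that add atoms: none
Why: Mizoroki–Heck arylation of the 1,1-disubstituted alkene with a bulky electron-rich phosphine, as a hindered electron-rich aryl bromide requires; β-hydride elimination towards the benzylic hydrogen should give the conjugated arylidene succinate with the aryl group trans to the C3 ester (E), the usual outcome of itaconate arylations.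

Step 7
Reactants: 11 dimethyl (E)-2-[[4,5-bis(benzyloxy)-2-[methoxy[3-(methoxymethoxy)-4-(tetrahydro-2H-pyran-2-yloxy)phenyl]methyl]phenyl]methylidene]butanedioate
Product: 12 dimethyl (E)-2-[[4,5-bis(benzyloxy)-2-[[4-hydroxy-3-(methoxymethoxy)phenyl](4-methylbenzenesulfonyl)methyl]phenyl]methylidene]butanedioate (racemic)
Conditions: p-TolSO2H (3 equiv), MeOH (5 equiv), CH2Cl2, 0 °C to rt
Reagents that add atoms: p-toluenesulfinic acid, Cc1ccc(cc1)S(=O)O
Why: Acid-mediated SN1 sulfone formation: the sulfinic acid cleaves the aryl THP acetal and ionises the doubly alkoxy-stabilised benzhydryl methyl ether, the sulfinate sulfur captures the cation (racemic benzhydryl carbon), and the MOM ether, benzyl ethers, esters and the electron-poor alkene should tolerate this weak acid.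

Step 8
Reactants: 12 dimethyl (E)-2-[[4,5-bis(benzyloxy)-2-[[4-hydroxy-3-(methoxymethoxy)phenyl](4-methylbenzenesulfonyl)methyl]phenyl]methylidene]butanedioate
Product: 14 dimethyl (1R,2S)-6,7-bis(benzyloxy)-1-[4-hydroxy-3-(methoxymethoxy)phenyl]-1,2-dihydronaphthalene-2,3-dicarboxylate, via quinone methide 13 (not isolated)
Conditions: N-(9-anthracenylmethyl)cinchoninium or N-(9-anthracenylmethyl)cinchonidinium chloride (10 mol %, whichever gives 1R), Cs2CO3 (2.5 equiv), toluene–CH2Cl2 (4:1), −20 °C, Ar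
Reagents that add atoms: none
Why: Proposed new method: Cs2CO3 deprotonates the C4' phenol and E1cB loss of p-toluenesulfinate from either enantiomer of 12 gives the same planar p-quinone methide 13, whose C2–H (alpha to an ester, allylic to C3=C4 and conjugated with the quinone methide through ring A) is removed to a dienolate paired with the cinchona-derived cation, and C2 then adds to the exocyclic C1 in a vinylogous 1,6-addition that rearomatises the pendant ring. The closest known reaction type is the phase-transfer-catalysed asymmetric 1,6-addition of carbon pronucleophiles to p-quinone methides released in situ from sulfones; the intramolecular use of an ester dienolate is the untested part. Ring B closes in a 6-exo-trig mode, since the attacked C1=C1' bond lies outside the new ring. C1 is set by the chiral ammonium ion pair, which can hydrogen-bond through its free hydroxyl and shields one face of the quinone methide, and C2 is set by thermodynamic control because it stays epimerisable under the base and settles trans to the C1 aryl group. The step needs bond formation through C2 and not through C4 or oxygen, and ring closure before external nucleophiles trap 13: the E geometry holds the CH2 next to C1, attack through C4 would give a four-membered ring, and the free C4' hydroxyl that the target itself carries makes the planar electrophile available.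

Step 9
Reactants: 14 dimethyl (1R,2S)-6,7-bis(benzyloxy)-1-[4-hydroxy-3-(methoxymethoxy)phenyl]-1,2-dihydronaphthalene-2,3-dicarboxylate
Product: 15 dimethyl (1R,2S)-6,7-bis(benzyloxy)-1-[4-(benzyloxy)-3-(methoxymethoxy)phenyl]-1,2-dihydronaphthalene-2,3-dicarboxylate
Conditions: BnBr, K2CO3, acetone, rt
Reagents that add atoms: benzyl bromide, BrCc1ccccc1
Why: Williamson O-benzylation of the only free phenol under a weak base, which can at most return C2 to the favoured trans arrangement.

Step 10
Reactants: 15 dimethyl (1R,2S)-6,7-bis(benzyloxy)-1-[4-(benzyloxy)-3-(methoxymethoxy)phenyl]-1,2-dihydronaphthalene-2,3-dicarboxylate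
Product: 16 dimethyl (1R,2S)-6,7-bis(benzyloxy)-1-[4-(benzyloxy)-3-hydroxyphenyl]-1,2-dihydronaphthalene-2,3-dicarboxylate
Conditions: conc. HCl (cat.), MeOH–THF, 45 °C
Reagents that add atoms: none
Why: Acid-catalysed acetal exchange should remove the MOM group as dimethoxymethane while aryl benzyl ethers, methyl esters (in methanol) and both stereocentres stay untouched.

Step 11
Reactants: 17 methyl bis(2,2,2-trifluoroethyl)phosphonoacetate
Product: 18 methyl 2-[bis(2,2,2-trifluoroethoxy)phosphoryl]-2-diazoacetate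
Conditions: 4-acetamidobenzenesulfonyl azide, DBU, MeCN, 0 °C to rt
Reagents that add atoms: 4-acetamidobenzenesulfonyl azide, CC(=O)Nc1ccc(cc1)S(=O)(=O)N=[N+]=[N-]
Why: Regitz diazo transfer to the acidic methylene between phosphoryl and ester groups.

Step 12
Reactants: 16 dimethyl (1R,2S)-6,7-bis(benzyloxy)-1-[4-(benzyloxy)-3-hydroxyphenyl]-1,2-dihydronaphthalene-2,3-dicarboxylate; 18 methyl 2-[bis(2,2,2-trifluoroethoxy)phosphoryl]-2-diazoacetate
Product: 19 dimethyl (1R,2S)-6,7-bis(benzyloxy)-1-[4-(benzyloxy)-3-[1-[bis(2,2,2-trifluoroethoxy)phosphoryl]-2-methoxy-2-oxoethoxy]phenyl]-1,2-dihydronaphthalene-2,3-dicarboxylate (both epimers at the phosphonate carbon)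
Conditions: Rh2(OAc)4 (2 mol %), toluene, 80 °C, slow addition of 18
Reagents that add atoms: none
Why: Rhodium carbenoid O–H insertion into the phenol, which should outrun any reaction with the ethers, the arenes or the electron-poor C3=C4 alkene; the new phosphonate-bearing carbon forms as both epimers and is flattened in step 13.

Step 13
Reactants: 19 dimethyl (1R,2S)-6,7-bis(benzyloxy)-1-[4-(benzyloxy)-3-[1-[bis(2,2,2-trifluoroethoxy)phosphoryl]-2-methoxy-2-oxoethoxy]phenyl]-1,2-dihydronaphthalene-2,3-dicarboxylate; 1 3,4-bis(benzyloxy)benzaldehyde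
Product: 20 dimethyl (1R,2S)-6,7-bis(benzyloxy)-1-[4-(benzyloxy)-3-[[(E)-1-[3,4-bis(benzyloxy)phenyl]-3-methoxy-3-oxoprop-1-en-2-yl]oxy]phenyl]-1,2-dihydronaphthalene-2,3-dicarboxylate
Conditions: KN(SiMe3)2 (1.0 equiv), 18-crown-6, THF, −78 °C; then 1, −78 °C
Reagents that add atoms: none
Why: Still–Gennari variant of the Horner–Wadsworth–Emmons olefination, in which the electron-poor bis(trifluoroethyl) phosphonate collapses from the kinetic adduct and should place the aldehyde aryl group cis to the ester and so trans to the aryloxy oxygen (E), while the far more acidic phosphonate C–H takes the single equivalent of base ahead of C2–H.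

Step 14
Reactants: 20 dimethyl (1R,2S)-6,7-bis(benzyloxy)-1-[4-(benzyloxy)-3-[[(E)-1-[3,4-bis(benzyloxy)phenyl]-3-methoxy-3-oxoprop-1-en-2-yl]oxy]phenyl]-1,2-dihydronaphthalene-2,3-dicarboxylate
Product: 21 (1R,2S)-6,7-bis(benzyloxy)-1-[4-(benzyloxy)-3-[[(E)-2-[3,4-bis(benzyloxy)phenyl]-1-carboxyethenyl]oxy]phenyl]-1,2-dihydronaphthalene-2,3-dicarboxylic acid
Conditions: LiOH·H2O (15 equiv), THF–MeOH–H2O, rt to 40 °C, Ar; then 1 M HCl to pH 2
Reagents that add atoms: lithium hydroxide, [Li+].[OH-]; water, O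
Why: Saponification of the three methyl esters with every phenol still protected; C2 is already in the thermodynamically preferred trans arrangement and loses its acidity once the carboxylate forms, and the enol ether has no base-mediated path to isomerise.

Step 15
Reactants: 21 (1R,2S)-6,7-bis(benzyloxy)-1-[4-(benzyloxy)-3-[[(E)-2-[3,4-bis(benzyloxy)phenyl]-1-carboxyethenyl]oxy]phenyl]-1,2-dihydronaphthalene-2,3-dicarboxylic acid
Product: 22 (1R,2S)-1-[3-[[(E)-1-carboxy-2-(3,4-dihydroxyphenyl)ethenyl]oxy]-4-hydroxyphenyl]-6,7-dihydroxy-1,2-dihydronaphthalene-2,3-dicarboxylic acid (CNP0241205.1)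
Conditions: BCl3 (1 M in CH2Cl2, 15 equiv), pentamethylbenzene (15 equiv), CH2Cl2, −78 °C; MeOH–H2O quench
Reagents that add atoms: none
Why: Lewis-acid debenzylation of the five aryl benzyl ethers at −78 °C with pentamethylbenzene as a non-basic benzyl cation scavenger, conditions that should leave the alkenes, the enol ether geometry, the carboxylic acids and both stereocentres untouched.

Compound list
1 | 3,4-bis(benzyloxy)benzaldehyde | O=Cc1ccc(OCc2ccccc2)c(OCc2ccccc2)c1 | starting material
2 | 2-bromo-4,5-bis(benzyloxy)benzaldehyde | O=Cc1cc(OCc2ccccc2)c(OCc2ccccc2)cc1Br | intermediate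
3 | catechol (benzene-1,2-diol) | Oc1ccccc1O | starting material
4 | 2-(methoxymethoxy)phenol | COCOc1ccccc1O | intermediate
5 | 4-bromo-2-(methoxymethoxy)phenol | COCOc1cc(Br)ccc1O | intermediate
6 | 2-[4-bromo-2-(methoxymethoxy)phenoxy]tetrahydro-2H-pyran, racemic | COCOc1cc(Br)ccc1OC1CCCCO1 | intermediate
7 | [3-(methoxymethoxy)-4-(tetrahydro-2H-pyran-2-yloxy)phenyl]lithium, not isolated | [Li]c1ccc(OC2CCCCO2)c(OCOC)c1 | intermediate
8 | lithium [4,5-bis(benzyloxy)-2-bromophenyl][3-(methoxymethoxy)-4-(tetrahydro-2H-pyran-2-yloxy)phenyl]methanolate, not isolated | [Li]OC(c1ccc(OC2CCCCO2)c(OCOC)c1)c1cc(OCc2ccccc2)c(OCc2ccccc2)cc1Br | intermediate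
9 | 2-[4-[[4,5-bis(benzyloxy)-2-bromophenyl](methoxy)methyl]-2-(methoxymethoxy)phenoxy]tetrahydro-2H-pyran, racemic mixture of diastereomers | COC(c1ccc(OC2CCCCO2)c(OCOC)c1)c1cc(OCc2ccccc2)c(OCc2ccccc2)cc1Br | intermediate
10 | dimethyl itaconate | C=C(CC(=O)OC)C(=O)OC | starting material
11 | dimethyl (E)-2-[[4,5-bis(benzyloxy)-2-[methoxy[3-(methoxymethoxy)-4-(tetrahydro-2H-pyran-2-yloxy)phenyl]methyl]phenyl]methylidene]butanedioate, E alkene, racemic mixture of diastereomers | COC(=O)C/C(C(=O)OC)=C\c1cc(OCc2ccccc2)c(OCc2ccccc2)cc1C(OC)c1ccc(OC2CCCCO2)c(OCOC)c1 | intermediate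
12 | dimethyl (E)-2-[[4,5-bis(benzyloxy)-2-[[4-hydroxy-3-(methoxymethoxy)phenyl](4-methylbenzenesulfonyl)methyl]phenyl]methylidene]butanedioate, E alkene, racemic at the sulfonyl-bearing carbon | COC(=O)C/C(C(=O)OC)=C\c1cc(OCc2ccccc2)c(OCc2ccccc2)cc1C(c1ccc(O)c(OCOC)c1)S(=O)(=O)c1ccc(C)cc1 | intermediate
13 | dimethyl (E)-2-[[4,5-bis(benzyloxy)-2-[[3-(methoxymethoxy)-4-oxocyclohexa-2,5-dien-1-ylidene]methyl]phenyl]methylidene]butanedioate, p-quinone methide, not isolated | COC(=O)C/C(C(=O)OC)=C\c1cc(OCc2ccccc2)c(OCc2ccccc2)cc1C=C1C=CC(=O)C(OCOC)=C1 | intermediate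
14 | dimethyl (1R,2S)-6,7-bis(benzyloxy)-1-[4-hydroxy-3-(methoxymethoxy)phenyl]-1,2-dihydronaphthalene-2,3-dicarboxylate, trans | COC(=O)C1=Cc2cc(OCc3ccccc3)c(OCc3ccccc3)cc2[C@@H](c2ccc(O)c(OCOC)c2)[C@@H]1C(=O)OC | intermediate
15 | dimethyl (1R,2S)-6,7-bis(benzyloxy)-1-[4-(benzyloxy)-3-(methoxymethoxy)phenyl]-1,2-dihydronaphthalene-2,3-dicarboxylate | COC(=O)C1=Cc2cc(OCc3ccccc3)c(OCc3ccccc3)cc2[C@@H](c2ccc(OCc3ccccc3)c(OCOC)c2)[C@@H]1C(=O)OC | intermediate
16 | dimethyl (1R,2S)-6,7-bis(benzyloxy)-1-[4-(benzyloxy)-3-hydroxyphenyl]-1,2-dihydronaphthalene-2,3-dicarboxylate | COC(=O)C1=Cc2cc(OCc3ccccc3)c(OCc3ccccc3)cc2[C@@H](c2ccc(OCc3ccccc3)c(O)c2)[C@@H]1C(=O)OC | intermediate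
17 | methyl bis(2,2,2-trifluoroethyl)phosphonoacetate | COC(=O)CP(=O)(OCC(F)(F)F)OCC(F)(F)F | starting material
18 | methyl 2-[bis(2,2,2-trifluoroethoxy)phosphoryl]-2-diazoacetate | COC(=O)C(=[N+]=[N-])P(=O)(OCC(F)(F)F)OCC(F)(F)F | intermediate
19 | dimethyl (1R,2S)-6,7-bis(benzyloxy)-1-[4-(benzyloxy)-3-[1-[bis(2,2,2-trifluoroethoxy)phosphoryl]-2-methoxy-2-oxoethoxy]phenyl]-1,2-dihydronaphthalene-2,3-dicarboxylate, both epimers at the phosphonate carbon | COC(=O)C1=Cc2cc(OCc3ccccc3)c(OCc3ccccc3)cc2[C@@H](c2ccc(OCc3ccccc3)c(OC(C(=O)OC)P(=O)(OCC(F)(F)F)OCC(F)(F)F)c2)[C@@H]1C(=O)OC | intermediate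
20 | dimethyl (1R,2S)-6,7-bis(benzyloxy)-1-[4-(benzyloxy)-3-[[(E)-1-[3,4-bis(benzyloxy)phenyl]-3-methoxy-3-oxoprop-1-en-2-yl]oxy]phenyl]-1,2-dihydronaphthalene-2,3-dicarboxylate, enol ether oxygen trans to the aryl group | COC(=O)C1=Cc2cc(OCc3ccccc3)c(OCc3ccccc3)cc2[C@@H](c2ccc(OCc3ccccc3)c(O/C(=C/c3ccc(OCc4ccccc4)c(OCc4ccccc4)c3)C(=O)OC)c2)[C@@H]1C(=O)OC | intermediate
21 | (1R,2S)-6,7-bis(benzyloxy)-1-[4-(benzyloxy)-3-[[(E)-2-[3,4-bis(benzyloxy)phenyl]-1-carboxyethenyl]oxy]phenyl]-1,2-dihydronaphthalene-2,3-dicarboxylic acid | OC(=O)C1=Cc2cc(OCc3ccccc3)c(OCc3ccccc3)cc2[C@@H](c2ccc(OCc3ccccc3)c(O/C(=C/c3ccc(OCc4ccccc4)c(OCc4ccccc4)c3)C(=O)O)c2)[C@@H]1C(=O)O | intermediate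
22 | (1R,2S)-1-[3-[[(E)-1-carboxy-2-(3,4-dihydroxyphenyl)ethenyl]oxy]-4-hydroxyphenyl]-6,7-dihydroxy-1,2-dihydronaphthalene-2,3-dicarboxylic acid | O=C(O)C1=Cc2cc(O)c(O)cc2[C@@H](c2ccc(O)c(O/C(=C/c3ccc(O)c(O)c3)C(=O)O)c2)[C@@H]1C(=O)O | target

Total step count: 15.
Longest linear sequence: 13 steps (3 → 4 → 5 → 6 → 9 → 11 → 12 → 14 → 15 → 16 → 19 → 20 → 21 → 22; steps 2–10 and 12–15).

Steps most likely to fail

Step 8. The ion pair may discriminate the two faces of the quinone methide poorly, or a catalyst-free closure mediated by caesium phenoxide may erode the selectivity. Deprotonation at C2 may also be too slow, so that 13 is lost to oligomerisation or to re-addition of sulfinate or water. The fallback uses known chemistry, sets out from 1 and returns at 16. Stobbe condensation of 1 with dimethyl succinate (NaOMe, MeOH, reflux) should give (E)-4-[3,4-bis(benzyloxy)phenyl]-3-(methoxycarbonyl)but-3-enoic acid F1, and methylation (MeI, K2CO3, DMF) dimethyl (E)-2-[3,4-bis(benzyloxy)benzylidene]butanedioate F2. Commercial 4-(benzyloxy)-3-hydroxybenzaldehyde is converted with MOMCl and i-Pr2NEt into 4-(benzyloxy)-3-(methoxymethoxy)benzaldehyde F3. The lithium dienolate of F2 (LiN(i-Pr)2, THF, −78 °C) adds through its CH2 carbon to F3; a cold AcOH quench gives the aldol adduct dimethyl (E)-2-[3,4-bis(benzyloxy)benzylidene]-3-[[4-(benzyloxy)-3-(methoxymethoxy)phenyl](hydroxy)methyl]butanedioate F4. TFA in CH2Cl2 (0 °C to rt) ionises the benzylic alcohol, closes ring B by Friedel–Crafts attack of ring A (C1–C8a bond, para to the 3-benzyloxy group) and removes the MOM group. This should give the racemic trans diester, that is 16 together with its enantiomer dimethyl (1S,2R)-6,7-bis(benzyloxy)-1-[4-(benzyloxy)-3-hydroxyphenyl]-1,2-dihydronaphthalene-2,3-dicarboxylate F5. Preparative HPLC on a cellulose tris(3,5-dimethylphenylcarbamate) phase separates the two, and the route continues from 16 at step 12.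

Step 13. Kinetic control may be lost during adduct formation and collapse, which would enrich the more stable enol ether with the aryl group cis to oxygen; competing deprotonation at C2 is a second concern. The fallback sets out from 1 and 16 and returns at 20, replacing olefination by a stereoretentive C–O coupling. Corey–Fuchs reaction of 1 (CBr4, PPh3, CH2Cl2) gives 1,2-bis(benzyloxy)-4-(2,2-dibromoethenyl)benzene F6. Treatment with n-BuLi and then ClCO2Me gives methyl 3-[3,4-bis(benzyloxy)phenyl]prop-2-ynoate F7. Syn-hydrostannation catalysed by Pd(PPh3)4 (Bu3SnH, THF) places tin alpha to the ester and gives methyl (E)-3-[3,4-bis(benzyloxy)phenyl]-2-(tributylstannyl)prop-2-enoate F8, in which the aryl group is cis to the ester. Iododestannylation (I2, CH2Cl2, 0 °C) with retention gives methyl (E)-3-[3,4-bis(benzyloxy)phenyl]-2-iodoprop-2-enoate F9. Ullmann-type O-vinylation of phenol 16 with F9 (CuI, N,N-dimethylglycine, Cs2CO3, 1,4-dioxane, 80 °C) proceeds with retention of alkene geometry and gives 20.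

Step 6. Oxidative addition and insertion may be sluggish at the hindered, electron-rich aryl bromide. Re-addition of the palladium hydride may move the new double bond to the Z isomer or out of conjugation, and the arylpalladium species may instead arylate the pendant ring intramolecularly. The fallback sets out from 9 and returns at 11. Bromine–lithium exchange of 9 (n-BuLi, THF, −78 °C) and a DMF quench give 4,5-bis(benzyloxy)-2-[methoxy[3-(methoxymethoxy)-4-(tetrahydro-2H-pyran-2-yloxy)phenyl]methyl]benzaldehyde F10. Stobbe condensation with dimethyl succinate (NaOMe, MeOH, reflux) gives (E)-4-[4,5-bis(benzyloxy)-2-[methoxy[3-(methoxymethoxy)-4-(tetrahydro-2H-pyran-2-yloxy)phenyl]methyl]phenyl]-3-(methoxycarbonyl)but-3-enoic acid F11. Methylation (MeI, K2CO3, DMF) gives 11; no free alkoxide is ever present next to the acceptor.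

Further compounds
F1 | step 8 | (E)-4-[3,4-bis(benzyloxy)phenyl]-3-(methoxycarbonyl)but-3-enoic acid | OC(=O)C/C(C(=O)OC)=C\c1ccc(OCc2ccccc2)c(OCc2ccccc2)c1
F2 | step 8 | dimethyl (E)-2-[3,4-bis(benzyloxy)benzylidene]butanedioate | COC(=O)C/C(C(=O)OC)=C\c1ccc(OCc2ccccc2)c(OCc2ccccc2)c1
F3 | step 8 | 4-(benzyloxy)-3-(methoxymethoxy)benzaldehyde | O=Cc1ccc(OCc2ccccc2)c(OCOC)c1
F4 | step 8 | dimethyl (E)-2-[3,4-bis(benzyloxy)benzylidene]-3-[[4-(benzyloxy)-3-(methoxymethoxy)phenyl](hydroxy)methyl]butanedioate, diastereomer mixture | COC(=O)C(C(O)c1ccc(OCc2ccccc2)c(OCOC)c1)/C(C(=O)OC)=C\c1ccc(OCc2ccccc2)c(OCc2ccccc2)c1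
F5 | step 8 | dimethyl (1S,2R)-6,7-bis(benzyloxy)-1-[4-(benzyloxy)-3-hydroxyphenyl]-1,2-dihydronaphthalene-2,3-dicarboxylate, enantiomer of 16 | COC(=O)C1=Cc2cc(OCc3ccccc3)c(OCc3ccccc3)cc2[C@H](c2ccc(OCc3ccccc3)c(O)c2)[C@H]1C(=O)OC
F6 | step 13 | 1,2-bis(benzyloxy)-4-(2,2-dibromoethenyl)benzene | BrC(Br)=Cc1ccc(OCc2ccccc2)c(OCc2ccccc2)c1
F7 | step 13 | methyl 3-[3,4-bis(benzyloxy)phenyl]prop-2-ynoate | COC(=O)C#Cc1ccc(OCc2ccccc2)c(OCc2ccccc2)c1
F8 | step 13 | methyl (E)-3-[3,4-bis(benzyloxy)phenyl]-2-(tributylstannyl)prop-2-enoate | CCCC[Sn](CCCC)(CCCC)/C(C(=O)OC)=C/c1ccc(OCc2ccccc2)c(OCc2ccccc2)c1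
F9 | step 13 | methyl (E)-3-[3,4-bis(benzyloxy)phenyl]-2-iodoprop-2-enoate | I/C(C(=O)OC)=C/c1ccc(OCc2ccccc2)c(OCc2ccccc2)c1
F10 | step 6 | 4,5-bis(benzyloxy)-2-[methoxy[3-(methoxymethoxy)-4-(tetrahydro-2H-pyran-2-yloxy)phenyl]methyl]benzaldehyde | O=Cc1cc(OCc2ccccc2)c(OCc2ccccc2)cc1C(OC)c1ccc(OC2CCCCO2)c(OCOC)c1
F11 | step 6 | (E)-4-[4,5-bis(benzyloxy)-2-[methoxy[3-(methoxymethoxy)-4-(tetrahydro-2H-pyran-2-yloxy)phenyl]methyl]phenyl]-3-(methoxycarbonyl)but-3-enoic acid | OC(=O)C/C(C(=O)OC)=C\c1cc(OCc2ccccc2)c(OCc2ccccc2)cc1C(OC)c1ccc(OC2CCCCO2)c(OCOC)c1
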